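## Retrosynthesis

1. The chroman C2–O bond is made last, by intramolecular Mitsunobu cyclisation (inversion) of an (R)-1,3-diarylpropan-1-ol onto the ortho phenol of the resorcinol-derived ring.
2. The carbinol stereocentre is set by Noyori asymmetric transfer hydrogenation of the dihydrochalcone. This avoids H2/Pd, which would destroy the prenyl and chromene alkenes.
3. The dihydrochalcone comes from Claisen–Schmidt condensation of the chromenyl methyl ketone with 2,4-dihydroxybenzaldehyde, then chemoselective enone C=C reduction.
4. The chromenyl ketone comes from 3',4'-dihydroxyacetophenone. The pyran ring is formed first (prenal annulation at the 4-OH and C5), then the prenyl group by O-allylation, Claisen rearrangement and cross-metathesis.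
5. Ring order: pyran, then prenyl, then the chroman ring last.

Assumption: prenal annulates at the more acidic 4-OH and the free C5, and the Claisen shift goes to C7, the only free ortho carbon.

## Route

**Step 1**
Reactants: 1 (3',4'-dihydroxyacetophenone), 2 (3-methylbut-2-enal, prenal)
Product: 3, 1-(8-hydroxy-2,2-dimethyl-2H-chromen-6-yl)ethanone
Conditions: 2 (2 equiv), pyridine, 125 °C, sealed tube, N2
Reagents that add atoms: prenal (2), CC(C)=CC=O (its C5 unit is incorporated as the pyran ring; net loss of H2O)
Why: Phenol–enal condensation followed by oxa-6π electrocyclisation (chromene annulation) occurs at the acidic 4-OH and the free C5. The 3-OH is the only other phenol, and its ortho carbon C2 is hindered and deactivated by the acetyl group, so the 3-OH remains free.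

**Step 2**
Reactants: 3, 4 (allyl bromide)
Product: 5, 1-(8-allyloxy-2,2-dimethyl-2H-chromen-6-yl)ethanone
Conditions: 4 (1.2 equiv), K2CO3, acetone, reflux
Reagents that add atoms: allyl bromide (4), C=CCBr
Why: Williamson O-allylation of the single free phenol. The ketone and chromene are unaffected.

**Step 3**
Reactants: 5
Product: 6, 1-(7-allyl-8-hydroxy-2,2-dimethyl-2H-chromen-6-yl)ethanone
Conditions: N,N-diethylaniline, 200 °C (or microwave, o-dichlorobenzene, 200 °C)
Reagents that add atoms: none
Why: Aromatic Claisen [3,3] rearrangement of the aryl allyl ether. It can only go to C7, the sole free ortho carbon, because C8a carries the pyran oxygen. The 2,2-dimethylchromene survives this temperature.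

**Step 4**
Reactants: 6, 7 (2-methylbut-2-ene)
Product: 8, 1-(8-hydroxy-2,2-dimethyl-7-(3-methylbut-2-en-1-yl)-2H-chromen-6-yl)ethanone
Conditions: Hoveyda–Grubbs II (5 mol%), 7 (30 equiv), 1,4-benzoquinone (10 mol%), CH2Cl2, 40 °C
Reagents that add atoms: 2-methylbut-2-ene (7), CC=C(C)C, which supplies the CMe2 terminus; propene is lost
Why: Olefin cross-metathesis converts the terminal allyl group into the prenyl group. Benzoquinone suppresses Ru–H isomerisation to the propenyl arene. The ring cis-alkene, hindered by the adjacent gem-dimethyl group, is not consumed.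

**Step 5**
Reactants: 8, 9 (2,4-dihydroxybenzaldehyde)
Product: 10, (E)-3-(2,4-dihydroxyphenyl)-1-(8-hydroxy-2,2-dimethyl-7-prenyl-2H-chromen-6-yl)prop-2-en-1-one
Conditions: KOH (6 equiv), EtOH/H2O, rt to 50 °C, N2; then H3O+
Reagents that add atoms: 2,4-dihydroxybenzaldehyde (9), O=Cc1ccc(O)cc1O (condensation with loss of H2O); KOH adds nothing
Why: Claisen–Schmidt (aldol) condensation of the methyl ketone enolate with the aldehyde gives the thermodynamic E-enone. Excess base keeps the phenols as phenoxides, and the alkenes are inert to base.

**Step 6**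
Reactants: 10
Product: 11, 3-(2,4-dihydroxyphenyl)-1-(8-hydroxy-2,2-dimethyl-7-prenyl-2H-chromen-6-yl)propan-1-one
Conditions: Cu(OAc)2·H2O (5 mol%), BINAP (5 mol%, racemic; the ligand is achiral in effect here), TMDS (4 equiv), toluene, rt; then TBAF, THF
Reagents that add atoms: none (only hydride/H is delivered; O-silyl groups formed on the phenols are removed by TBAF)
Why: Copper-hydride conjugate (1,4) reduction (Cu–H/silane) reduces only the enone C=C. The aryl ketone, the trisubstituted prenyl alkene and the chromene alkene are left intact. No stereocentre is formed here.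

**Step 7**
Reactants: 11
Product: 12, (R)-3-(2,4-dihydroxyphenyl)-1-(8-hydroxy-2,2-dimethyl-7-prenyl-2H-chromen-6-yl)propan-1-ol
Conditions: (R,R)-RuCl(p-cymene)(TsDPEN) (2 mol%), HCO2H/Et3N 5:2, CH2Cl2, 30 °C
Reagents that add atoms: none (hydride from formate; CO2 is lost)
Why: Noyori asymmetric transfer hydrogenation. The (R,R)-catalyst delivers hydride to one enantioface of the aryl alkyl ketone, giving the (R)-alcohol (OH > Ar > CH2 > H). This sets the only stereocentre. The alkenes and phenols are untouched.

**Step 8**
Reactants: 12
Product: 13, Kazinol B, (S)-7-hydroxyflavan with the 7-prenyl-8-hydroxy-2,2-dimethylchromene A-ring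
Conditions: PPh3 (1.5 equiv), DIAD (1.5 equiv), THF (0.005 M), 0 °C to rt
Reagents that add atoms: none (Ph3P=O and the hydrazine dicarboxylate are by-products; net loss of H2O)
Why: Intramolecular Mitsunobu etherification (6-exo-tet SN2) of the ortho phenol onto the activated carbinol proceeds with inversion, so the (R)-alcohol gives the (S)-chroman. High dilution favours ring closure over intermolecular etherification of the other phenols.

## Compound list

| # | Name | SMILES | Role |
|---|---|---|---|
| 1 | 3',4'-dihydroxyacetophenone | CC(=O)c1ccc(O)c(O)c1 | starting material |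
| 2 | 3-methylbut-2-enal (prenal) | CC(C)=CC=O | starting material |
| 3 | 1-(8-hydroxy-2,2-dimethyl-2H-chromen-6-yl)ethanone | CC(=O)c1cc2C=CC(C)(C)Oc2c(O)c1 | intermediate |
| 4 | allyl bromide | C=CCBr | starting material |
| 5 | 1-(8-allyloxy-2,2-dimethyl-2H-chromen-6-yl)ethanone | CC(=O)c1cc2C=CC(C)(C)Oc2c(OCC=C)c1 | intermediate |
| 6 | 1-(7-allyl-8-hydroxy-2,2-dimethyl-2H-chromen-6-yl)ethanone | CC(=O)c1cc2C=CC(C)(C)Oc2c(O)c1CC=C | intermediate |
| 7 | 2-methylbut-2-ene | CC=C(C)C | starting material |
| 8 | 1-(8-hydroxy-2,2-dimethyl-7-prenyl-2H-chromen-6-yl)ethanone | CC(=O)c1cc2C=CC(C)(C)Oc2c(O)c1CC=C(C)C | intermediate |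
| 9 | 2,4-dihydroxybenzaldehyde | O=Cc1ccc(O)cc1O | starting material |
| 10 | (E)-3-(2,4-dihydroxyphenyl)-1-(8-hydroxy-2,2-dimethyl-7-prenyl-2H-chromen-6-yl)prop-2-en-1-one | O=C(/C=C/c1ccc(O)cc1O)c1cc2C=CC(C)(C)Oc2c(O)c1CC=C(C)C | intermediate |
| 11 | 3-(2,4-dihydroxyphenyl)-1-(8-hydroxy-2,2-dimethyl-7-prenyl-2H-chromen-6-yl)propan-1-one | O=C(CCc1ccc(O)cc1O)c1cc2C=CC(C)(C)Oc2c(O)c1CC=C(C)C | intermediate |
| 12 | (R)-3-(2,4-dihydroxyphenyl)-1-(8-hydroxy-2,2-dimethyl-7-prenyl-2H-chromen-6-yl)propan-1-ol | O[C@H](CCc1ccc(O)cc1O)c1cc2C=CC(C)(C)Oc2c(O)c1CC=C(C)C | intermediate |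
| 13 | Kazinol B, (S)-flavan | CC(C)=CCc1c([C@@H]2CCc3ccc(O)cc3O2)cc2c(c1O)OC(C)(C)C=C2 | target |

## Totals

Total steps: 8. Longest linear sequence: 8.

## Three steps most likely to fail

1. **Step 8 (Mitsunobu).** The carbinol carbon is para to the pyran oxygen, so ionisation could partly racemise it, and the free phenols could etherify intermolecularly.
   - Fallback: use 2-bromo-4-hydroxybenzaldehyde in place of 9 and carry it through with the (S,S)-catalyst in Step 7. Close the ring by Pd-catalysed (RockPhos) intramolecular C–O coupling of the alcohol onto the aryl bromide. This retains the carbinol configuration and needs no SN2 at the benzylic carbon.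
2. **Step 6 (enone conjugate reduction; Step 5 chalcone formation is the linked risk).** The electron-rich hydroxychalcone is a poor acceptor, the free phenols consume silane, and reduction of the chromene or prenyl alkene is a risk.
   - Fallback: skip the chalcone and Step 6 altogether. Generate the o-quinone methide from 2,4-dihydroxybenzyl alcohol (from 9 by NaBH4 reduction) with base, and add the enolate of 8 to give 11 directly.
3. **Step 1 (chromene annulation on the catechol).** Selectivity for the 4-OH/C5 site, and oxidation or side reactions of the free catechol OH, are uncertain.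
   - Fallback: alkylate the more acidic 4-OH selectively with 3-chloro-3-methylbut-1-yne (K2CO3, KI, CuI). Then heat the aryl propargyl ether in N,N-diethylaniline to trigger the Claisen / [1,5]-H shift / 6π-electrocyclisation cascade to give 3. The 3-OH blocks the other ortho position, so the cascade can only go to C5.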